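**Remark on the chemistry:** the target has no stereocentre, so no configuration has to be set; 1-SEM-imidazole 1 is taken as a catalogue compound (SEM = [2-(trimethylsilyl)ethoxy]methyl).

## Analysis of the target

Lepidine C is an achiral diaryl ether built from four aromatic rings: ring A is a 1,2,4-trisubstituted benzene (C1 carries the ether oxygen, C2 a CH2–imidazol-2-yl arm, C4 the methoxy group), ring B is a meta-disubstituted benzene (C1' carries the same ether oxygen, C3' the second CH2–imidazol-2-yl arm), and rings C and D are 2-substituted 1H-imidazoles with free N–H and unsubstituted C4/C5. There is no stereocentre, so every problem is one of regio- and chemoselectivity. The feature the plan rests on is that ring A with ring C and ring B with ring D are the same unit, a 2-benzylimidazole oxygenated meta to the CH2 group. The two units are joined by one bond, from the phenolic oxygen on C1' of ring B to C1 of ring A, the carbon para to the C4 methoxy group and ortho to the C2 arm, which is the connectivity of a para C–O phenol coupling and makes the molecule a cross-dimer. That C1–O bond is the hard bond: ring A is electron-rich (oxygen para) and ortho-substituted, which rules out SNAr and slows metal insertion into a C1–halogen bond. The imidazoles are the sensitive groups, because N–H (pKa about 14) and the basic N3 compete with a phenol for any aryl electrophile and bind copper and palladium, and the ring A imidazole sits where it can close onto C1. C4/C5 of the imidazoles are open to electrophiles, and both CH2 groups are doubly activated, hence acidic and oxidisable.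

## Retrosynthetic reasoning

**8 to 7 (two N–CH2 bonds).** The last operation only removes the two SEM groups from N1 of rings C and D of bis-SEM ether 7. The groups are there for one reason: an imidazole without N–H cannot be N-arylated in the key step. SEM is chosen because it survives an alkyllithium, a hot thiolate, sulfonic acid at room temperature and copper catalysis, and leaves in hot aqueous acid that touches neither the diaryl ether nor the methyl ether.

**7 to 4 and 5 (the C1–O bond of ring A).** The ether is cut between C1 of ring A and the oxygen, so that ring A arrives as the plain anisole monomer 4 with a hydrogen on that carbon and ring B arrives as the phenol monomer 5. The cut is made here and not on the ring B side because C1 of ring A is para to the methoxy group. That position is where a bulky trivalent-iodine electrophile attacks an anisole on its own, whereas C1' of ring B is meta to its only substituent and has no innate C–H selectivity. What is gained: both partners are the same monomer, no halogen has to be placed, and both imidazoles are already in place. The forward reaction must convert the C–H bond of 4 into the aryl(mesityl)iodonium salt 6 in the flask and then couple 6 with the phenoxide of 5 under copper catalysis, at oxygen and not at nitrogen.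

**5 to 4 (the O–CH3 bond).** The phenol partner is the anisole partner minus its methyl group. One monomer therefore serves both halves, and the methoxy group of the target is simply the one that is not cleaved. The forward reaction is a nucleophilic demethylation by a thiolate, which the base-stable SEM group should tolerate.

**4 to 1 and 2 (the CH2–C2 bond of the imidazole).** The imidazole ring is bought intact and already protected as 1. Its C2–H is the most acidic position, so lithiation gives the C2 anion 3, which is joined to the benzylic carbon of bromide 2. Cutting here, rather than building the heterocycle from a nitrile, gives the protected monomer in one step.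

## Alternatives that were turned down

Alternative 1: The textbook route. Disconnection: the same ether oxygen, but between an aryl bromide and a phenol, with both imidazoles built afterwards. Forward key step: copper-catalysed Ullmann coupling of the bromide 2-(2-bromo-5-methoxyphenyl)acetonitrile A1 with the phenol 2-(3-hydroxyphenyl)acetonitrile A2 to the bis-nitrile A3, followed by two Pinner-type imidazole annulations. Turned down for three reasons:
- The bromine of A1 sits on an electron-rich, ortho-substituted ring, so insertion of copper is slow and needs hot base. Under those conditions the benzylic nitrile CH2 groups (pKa about 22) of A1, A2 and A3 are deprotonated and open C-arylation and self-condensation channels.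
- Each heterocycle then costs two operations on the bis-functional substrate A3, with mono/bis mixtures at each stage.
- Two different arene building blocks, A1 and A2, are needed, where the dimeric nature of the target allows one.

Alternative 2: Two-directional attachment of the imidazoles. Disconnection: both benzylic carbon–imidazole C2 bonds at once. Forward key step: SNAr of 3-hydroxybenzaldehyde A5 on 2-fluoro-5-methoxybenzaldehyde A4 to the dialdehyde A6, double addition of the lithio-imidazole 3 to give the bis-carbinol A7, then double deoxygenation and deprotection. Turned down for two reasons:
- The phenoxide of A5 must displace the fluorine of A4, which is para to the methoxy group, so the Meisenheimer intermediate is destabilised and the SNAr needs forcing.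
- More seriously, both carbinols of A7 lie between an arene and an imidazole that is protonated under ionic reduction conditions. The benzylic cation is disfavoured, so each oxygen would have to be removed by a radical sequence of two operations. The route grows to six or more steps without using the identity of the two halves.

Alternative 3: Ring A from a saturated ring. Disconnection: ring A and its C2–CH2 bond together. Forward key step: aldol condensation of cyclohexane-1,4-dione A8 with 1H-imidazole-2-carbaldehyde A9 and tautomerisation to the hydroquinone A10. Turned down for two reasons:
- A8 and A9 are simple, but their product A10 has two phenolic hydroxyls that differ only by the ortho arm. The target needs the methyl group on the unhindered one and the aryl group on the hindered one, and nothing in the structure enforces that order.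
- Ring B with its own imidazole would still have to be joined to the hindered phenol of A10 by a metal-catalysed coupling beside free N–H groups, which brings back the problem of the textbook route with extra protection steps.

Key step: step 3

## Route

Step 1
Reactants: 1 1-{[2-(trimethylsilyl)ethoxy]methyl}-1H-imidazole (1-SEM-imidazole); 2 1-(bromomethyl)-3-methoxybenzene (3-methoxybenzyl bromide)
Product: 4 2-(3-methoxybenzyl)-1-{[2-(trimethylsilyl)ethoxy]methyl}-1H-imidazole, via 2-lithio-1-SEM-imidazole 3 (not isolated)
Conditions: n-BuLi, THF, −78 °C; then 2, −78 °C to rt
Reagents that add atoms: none
Why: Directed C2-lithiation of an N-protected imidazole (C2–H is the most acidic site and the SEM oxygen assists) followed by SN2 benzylation of the C2 anion; the benzylic bromide is primary and activated, and no other electrophilic site is present.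

Step 2
Reactants: 4 2-(3-methoxybenzyl)-1-{[2-(trimethylsilyl)ethoxy]methyl}-1H-imidazole
Product: 5 3-[(1-{[2-(trimethylsilyl)ethoxy]methyl}-1H-imidazol-2-yl)methyl]phenol
Conditions: NaSEt, DMF, 130 °C; then aq HCl to pH 7
Reagents that add atoms: none
Why: Thiolate-mediated SN2 demethylation of an aryl methyl ether (attack at the methyl carbon, phenoxide as leaving group); the SEM group is an N,O-acetal that is stable to base and to soft nucleophiles, and the rest of the molecule has no electrophilic site.

Step 3
Reactants: 4 2-(3-methoxybenzyl)-1-{[2-(trimethylsilyl)ethoxy]methyl}-1H-imidazole; 5 3-[(1-{[2-(trimethylsilyl)ethoxy]methyl}-1H-imidazol-2-yl)methyl]phenol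
Product: 7 2-[(5-methoxy-2-{3-[(1-{[2-(trimethylsilyl)ethoxy]methyl}-1H-imidazol-2-yl)methyl]phenoxy}phenyl)methyl]-1-{[2-(trimethylsilyl)ethoxy]methyl}-1H-imidazole (bis-SEM lepidine C), via aryl(mesityl)iodonium tosylate 6 (not isolated)
Conditions: 4, MesI(OAc)2 (0.95 equiv), TsOH·H2O (2.2 equiv), CH2Cl2–CF3CH2OH, rt; concentrate; then 5, i-Pr2NEt, Cu(MeCN)4BF4 (10 mol %), CH2Cl2, rt
Reagents that add atoms: none
Why: The closest known reaction type is the one-pot para-selective C–H aryloxylation of electron-rich arenes with phenols, through an unsymmetrical diaryliodonium salt made in the flask and coupled under monovalent-copper catalysis. In stage one MesI(OAc)2 and TsOH give [hydroxy(tosyloxy)iodo]mesitylene, whose cationic trivalent iodine attacks 4 by electrophilic aromatic substitution to give 6; the second equivalent of TsOH keeps the imidazole N3 protonated, so the heterocycle neither binds iodine nor is attacked at C4/C5. For site selectivity, of the three free positions activated by the methoxy group the bulky iodane should take the one para to it (C6 of the benzyl ring, the future C1 of ring A); the two ortho positions are electronically second best and sterically worse, and the protonated arm deactivates its own ortho and para positions about equally, so it should not change that order. In stage two, after acetic acid and the fluoro alcohol are removed, the amine base frees the phenoxide of 5, monovalent copper inserts into the less hindered aryl–iodine bond of 6 (the two ortho methyl groups make mesityl the bystander, and the neighbouring N3 can deliver copper to the ring A carbon), and C–O reductive elimination from the aryl trivalent-copper phenoxide gives 7 and iodomesitylene. Chemoselectivity for oxygen over nitrogen rests on the SEM groups: neither imidazole has an N–H to arylate, and quaternisation of N3 should not compete with an anionic phenoxide on copper at room temperature. No ring is closed and no stereocentre is formed; the step joins the two halves at the one hindered, electron-rich C–O bond directly from a C–H bond.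

Step 4
Reactants: 7 bis-SEM lepidine C
Product: 8 lepidine C (2-({2-[3-(1H-imidazol-2-ylmethyl)phenoxy]-5-methoxyphenyl}methyl)-1H-imidazole)
Conditions: 3 M aq HCl, EtOH, 80 °C; then aq NaHCO3
Reagents that add atoms: none
Why: Acid hydrolysis of the two N,O-acetal (SEM) groups: loss of 2-(trimethylsilyl)ethanol gives an N-methylene iminium ion, which water cleaves to the N–H imidazole and formaldehyde; the diaryl ether and the aryl methyl ether are inert to dilute HCl at this temperature.

## Compound list

1 | 1-{[2-(trimethylsilyl)ethoxy]methyl}-1H-imidazole (1-SEM-imidazole) | C[Si](C)(C)CCOCn1ccnc1 | starting material
2 | 1-(bromomethyl)-3-methoxybenzene (3-methoxybenzyl bromide) | COc1cccc(CBr)c1 | starting material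
3 | 2-lithio-1-{[2-(trimethylsilyl)ethoxy]methyl}-1H-imidazole | [Li]c1nccn1COCC[Si](C)(C)C | intermediate
4 | 2-(3-methoxybenzyl)-1-{[2-(trimethylsilyl)ethoxy]methyl}-1H-imidazole | COc1cccc(Cc2nccn2COCC[Si](C)(C)C)c1 | intermediate
5 | 3-[(1-{[2-(trimethylsilyl)ethoxy]methyl}-1H-imidazol-2-yl)methyl]phenol | Oc1cccc(Cc2nccn2COCC[Si](C)(C)C)c1 | intermediate
6 | [4-methoxy-2-({1-[(2-(trimethylsilyl)ethoxy)methyl]-1H-imidazol-2-yl}methyl)phenyl](2,4,6-trimethylphenyl)iodonium tosylate (in the flask its N3 is protonated as a second tosylate) | COc1ccc([I+]c2c(C)cc(C)cc2C)c(Cc2nccn2COCC[Si](C)(C)C)c1.Cc1ccc(S(=O)(=O)[O-])cc1 | intermediate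
7 | 2-[(5-methoxy-2-{3-[(1-{[2-(trimethylsilyl)ethoxy]methyl}-1H-imidazol-2-yl)methyl]phenoxy}phenyl)methyl]-1-{[2-(trimethylsilyl)ethoxy]methyl}-1H-imidazole | COc1ccc(Oc2cccc(Cc3nccn3COCC[Si](C)(C)C)c2)c(Cc2nccn2COCC[Si](C)(C)C)c1 | intermediate
8 | lepidine C | COc1ccc(Oc2cccc(Cc3ncc[nH]3)c2)c(Cc2ncc[nH]2)c1 | target

## Step count and risks

Total step count: 4. Longest linear sequence: 4 steps (step 1, step 2, step 3, step 4; compound 4 from step 1 enters step 3 directly and, through step 2, as 5).

Steps least certain to work:

**Step 3 (key step).** Three processes can go wrong.
- The iodane substitution may be slow or misdirected. The arm on the anisole ring is a protonated imidazolylmethyl group, which withdraws electron density and stands ortho to the carbon that must react, so attack ortho to the methoxy group or incomplete conversion is possible.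
- In the copper stage, the two imidazole N3 atoms may sequester the catalyst, N3 of the ring A arm may close onto the aryl–copper carbon, or some mesityl may be transferred.
- Trivalent iodine left over from stage one would oxidise phenol 5; the slight deficit of the iodane is meant to limit this.

The fallback separates C–H functionalisation from C–O coupling and uses a classical aryl halide. It sets out from 4: para-iodination with N-iodosuccinimide in CF3CO2H/MeCN (imidazole protonated, iodine enters para to the methoxy group) should give 2-(2-iodo-5-methoxybenzyl)-1-SEM-imidazole F1. An Ullmann ether coupling of F1 with 5 (CuI, N,N-dimethylglycine, Cs2CO3, dioxane, 100 °C) then returns to the route at 7.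

**Step 1.** The product 4 carries a CH2 group activated by both an arene and an imidazole. Proton transfer from this CH2 to the lithio species 3 would cause double benzylation and stall conversion, and bromine–lithium exchange with 2 would lead to homocoupling of the benzyl unit. The fallback reverses the polarity of the bond formation. It sets out from 1: lithiation to 3 and quenching with I2 gives 2-iodo-1-SEM-imidazole F2. A Negishi coupling of F2 with commercial 3-methoxybenzylzinc chloride (Pd(PPh3)4, zerovalent palladium, THF, 60 °C) returns to the route at 4.

**Step 2.** The hot thiolate may attack the SEM group as well as the methyl ether (substitution at the N–CH2–O carbon with loss of imidazolide, or attack at silicon). That would strip the N-protection the key step relies on. The fallback unveils the phenol by hydrogenolysis instead of nucleophilic dealkylation. It sets out from 1: lithiation to 3 and alkylation with commercial 3-(benzyloxy)benzyl bromide gives 2-[3-(benzyloxy)benzyl]-1-SEM-imidazole F3. Hydrogenolysis of the benzyl ether of F3 (H2, Pd/C, EtOH) returns to the route at 5.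

## Further compounds

F1 | step 3 | 2-(2-iodo-5-methoxybenzyl)-1-{[2-(trimethylsilyl)ethoxy]methyl}-1H-imidazole | COc1ccc(I)c(Cc2nccn2COCC[Si](C)(C)C)c1
F2 | step 1 | 2-iodo-1-{[2-(trimethylsilyl)ethoxy]methyl}-1H-imidazole | C[Si](C)(C)CCOCn1ccnc1I
F3 | step 2 | 2-[3-(benzyloxy)benzyl]-1-{[2-(trimethylsilyl)ethoxy]methyl}-1H-imidazole | C[Si](C)(C)CCOCn1ccnc1Cc1cccc(OCc2ccccc2)c1
A1 | alternative 1 | 2-(2-bromo-5-methoxyphenyl)acetonitrile | COc1ccc(Br)c(CC#N)c1
A2 | alternative 1 | 2-(3-hydroxyphenyl)acetonitrile | N#CCc1cccc(O)c1
A3 | alternative 1 | 2-{2-[3-(cyanomethyl)phenoxy]-5-methoxyphenyl}acetonitrile | COc1ccc(Oc2cccc(CC#N)c2)c(CC#N)c1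
A4 | alternative 2 | 2-fluoro-5-methoxybenzaldehyde | COc1ccc(F)c(C=O)c1
A5 | alternative 2 | 3-hydroxybenzaldehyde | O=Cc1cccc(O)c1
A6 | alternative 2 | 2-(3-formylphenoxy)-5-methoxybenzaldehyde | COc1ccc(Oc2cccc(C=O)c2)c(C=O)c1
A7 | alternative 2 | bis-carbinol from double addition of 2-lithio-1-SEM-imidazole to A6 (mixture of diastereomers, configuration at the two carbinol carbons not defined) | COc1ccc(Oc2cccc(C(O)c3nccn3COCC[Si](C)(C)C)c2)c(C(O)c2nccn2COCC[Si](C)(C)C)c1
A8 | alternative 3 | cyclohexane-1,4-dione | O=C1CCC(=O)CC1
A9 | alternative 3 | 1H-imidazole-2-carbaldehyde | O=Cc1ncc[nH]1
A10 | alternative 3 | 2-(1H-imidazol-2-ylmethyl)benzene-1,4-diol | Oc1ccc(O)c(Cc2ncc[nH]2)c1
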